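**Plan**
- Retrosynthesis: cut the C1–benzoyl bond, then C5–C6 (ring B and the cage), then C3–C4 and C1–C9 together (ring A), which leaves a hydroazulene silyl enol ether (rings E and D) and geranylmalonyl dichloride.
- Rings E and D are cut at C11–C3 and C1–C2 back to an acyclic alkyne–vinylcyclopropane.
- Forward: chain assembly, then rings E and D in one rhodium-catalysed (5+2) cycloaddition, ring A by double C-acylation, ring B and the cage by radical closure, and the benzoyl group last.
- Stereochemistry: a reagent-controlled Charette cyclopropanation sets one cyclopropane carbon, and the (5+2) step relays it to C11. A racemic cyclopropane would give racemic material whatever the catalyst, so this is where the absolute configuration enters.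
- C11 then directs C3 and, through the tether, C1 in the key step; C5 and C7 are fixed by the geometry of the cage.

Key step: step 16

Remark: atom numbers are those of the target. Ring A is C1(benzoyl)–C2(=O)–C3–C4(=O)–C5(geranyl)–C9(=O), C6 is the CH2 between C5 and C7, C8 and C12 are the two CMe2 carbons, C10 links C7 and C11, and ring D is C3–C11–C12–C13–C14. Centres that are erased later (C2/C3 in 17–19, C5 in 26 and 28) are drawn without configuration.

**Route**

Step 1
Reactants: 1 isobutyronitrile; 2 (4-bromobut-1-yn-1-yl)trimethylsilane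
Product: 3 2,2-dimethyl-6-(trimethylsilyl)hex-5-ynenitrile
Conditions: LiN(i-Pr)2, THF, −78 °C; then 2, DMPU, −78 → 23 °C
Reagents that add atoms: none
Why: SN2 alkylation of the lithiated nitrile builds the quaternary C12, and the silyl cap keeps the alkyne C–H from quenching the carbanion.

Step 2
Reactants: 3
Product: 5 2,2-dimethyl-6-(trimethylsilyl)hex-5-ynal, via aldimine 4 (not isolated)
Conditions: i-Bu2AlH, CH2Cl2, −78 °C; then 1 M aq. HCl, 0 °C
Reagents that add atoms: water, O
Why: partial reduction of the nitrile by the aluminium hydride stops at the N-aluminoimine, which is hydrolysed to the aldehyde on work-up, and the quaternary α-carbon excludes enolization.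

Step 3
Reactants: 5; 6 3-methylbutan-2-one
Product: 9 (4E)-2,6,6-trimethyldec-4-en-9-yn-3-one, via desilylated aldehyde 7 (not isolated), via aldol adduct 8 (not isolated)
Conditions: NaOH, EtOH–H2O, 6 (5 equiv), 23 → 60 °C
Reagents that add atoms: none
Why: Claisen–Schmidt condensation of the non-enolizable aldehyde at the methyl group of 6 (the aldol on the methine side cannot dehydrate and reverts) should give the (E)-enone, and hydroxide removes the alkynyl silyl group in the same flask.

Step 4
Reactants: 9
Product: 10 (4E)-2,6,6-trimethyldeca-2,4-dien-9-yn-3-yl trifluoromethanesulfonate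
Conditions: KN(SiMe3)2, THF, −78 °C; then PhNTf2, −78 → 0 °C; aq. NH4Cl
Reagents that add atoms: N-phenylbis(trifluoromethanesulfonimide), O=S(=O)(N(c1ccccc1)S(=O)(=O)C(F)(F)F)C(F)(F)F
Why: enolate O-triflation; the enone can lose only the α′ methine hydrogen (C12 is quaternary, so there is no γ-hydrogen), which gives a single cross-conjugated enol triflate, and the less acidic alkyne C–H is left as it is.

Step 5
Reactants: 10
Product: 11 (3E)-5,5-dimethyl-2-(propan-2-ylidene)non-3-en-8-yn-1-ol
Conditions: Bu3SnCH2OH, Pd(PPh3)4 (5 mol %), LiCl, 1,4-dioxane, 90 °C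
Reagents that add atoms: (tributylstannyl)methanol, OC[Sn](CCCC)(CCCC)CCCC
Why: Stille coupling of the enol triflate with the hydroxymethyl stannane transfers CH2OH (the future C6) in preference to butyl and leaves both alkene geometries unchanged.

Step 6
Reactants: 11
Product: 12 {(1S)-1-[(1E)-3,3-dimethylhept-1-en-6-yn-1-yl]-2,2-dimethylcyclopropyl}methanol
Conditions: Et2Zn (2.2 equiv), CH2I2 (4.4 equiv), DME, CH2Cl2, −10 °C; then 11 and (4S,5S)-2-butyl-N,N,N′,N′-tetramethyl-1,3,2-dioxaborolane-4,5-dicarboxamide (1.2 equiv), −10 → 23 °C
Reagents that add atoms: diiodomethane, ICI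
Why: Charette asymmetric Simmons–Smith cyclopropanation, in which the zinc alkoxide bound to the chiral dioxaborolane delivers CH2 to one face of the allylic, tetrasubstituted alkene only; by the established facial model the (4S,5S) ligand should set the quaternary cyclopropane carbon (future C7) as S.

Step 7
Reactants: 12
Product: 13 [(8aR)-1,1,6,6-tetramethyl-1,2,3,5,6,8a-hexahydroazulen-7-yl]methanol
Conditions: [Rh(CO)2Cl]2 (5 mol %), toluene (0.02 M), 80 °C
Reagents that add atoms: none
Why: rhodium-catalysed intramolecular (5+2) cycloaddition of the alkyne with the vinylcyclopropane, in which monovalent rhodium should cleave the less substituted C7–CH2 bond so that the gem-dimethyl carbon C8 stays next to C7; only the conformer with C8 s-cis to the alkene can close the seven-membered ring, so the cyclopropane configuration fixes the alkene face that bonds to C3 and is transferred to C11.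

Step 8
Reactants: 13
Product: 16 (8aR)-1,1,6,6-tetramethyl-7-methylidene-1,2,3,5,6,7,8,8a-octahydroazulene, via sulfonylhydrazine 14 (not isolated), via allylic diazene 15 (not isolated)
Conditions: PPh3, DEAD, 2-nitrobenzenesulfonylhydrazide, N-methylmorpholine, −30 °C; then 23 °C
Reagents that add atoms: none
Why: Myers reductive 1,3-transposition (Mitsunobu displacement of the primary allylic alcohol, loss of sulfinic acid, retro-ene loss of N2 from the diazene) moves the double bond to C7=C6 and puts hydrogen on C10 without touching C11.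

Step 9
Reactants: 16
Product: 17 (8aR)-3a,4-epoxy-1,1,6,6-tetramethyl-7-methylidenedecahydroazulene (C2–C3 epoxide)
Conditions: m-CPBA (1.0 equiv), NaHCO3, CH2Cl2, −20 → 0 °C
Reagents that add atoms: 3-chloroperbenzoic acid, O=C(OO)c1cccc(Cl)c1
Why: Prilezhaev epoxidation should be faster at the trisubstituted ring alkene C2=C3 than at the 1,1-disubstituted methylidene shielded by the quaternary C8, and the epoxide configuration is irrelevant because C2 and C3 return to sp2.

Step 10
Reactants: 17
Product: 18 (8aS)-1,1,6,6-tetramethyl-7-methylidenedecahydroazulen-4-ol (C2 alcohol)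
Conditions: Cp2TiCl2 (10 mol %), Mn dust, 2,4,6-collidine hydrochloride, 1,4-cyclohexadiene, THF, 23 °C
Reagents that add atoms: none
Why: titanocene-catalysed reductive epoxide opening, in which trivalent titanium (Cp2TiCl) cleaves the C3–O bond to the more substituted C3 radical, which takes hydrogen from 1,4-cyclohexadiene, so that oxygen stays on C2.

Step 11
Reactants: 18
Product: 19 (8aS)-1,1,6,6-tetramethyl-7-methylideneoctahydroazulen-4(1H)-one
Conditions: Dess–Martin periodinane, NaHCO3, CH2Cl2, 23 °C
Reagents that add atoms: none
Why: Dess–Martin oxidation of the secondary alcohol under buffered conditions gives the C2 ketone and leaves the methylidene group alone; C11 is β to the carbonyl and cannot epimerize.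

Step 12
Reactants: 19
Product: 20 trimethyl{[(8aR)-1,1,6,6-tetramethyl-7-methylidene-1,2,3,5,6,7,8,8a-octahydroazulen-4-yl]oxy}silane
Conditions: Me3SiCl, NaI, Et3N, MeCN, 40 °C
Reagents that add atoms: chlorotrimethylsilane, C[Si](C)(C)Cl
Why: enol silylation under equilibrating conditions (Me3SiI formed in the flask) should favour the tetrasubstituted C2=C3 enol ether, exocyclic to the five-membered ring D, over the C1=C2 isomer.

Step 13
Reactants: 21 diethyl malonate; 22 geranyl bromide
Product: 23 diethyl 2-[(2E)-3,7-dimethylocta-2,6-dien-1-yl]propanedioate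
Conditions: NaH, THF, 0 °C (21 in 1.5-fold excess); then 22, 0 → 23 °C
Reagents that add atoms: none
Why: malonic ester alkylation, in which the soft malonate anion attacks the primary allylic bromide by SN2 without allylic transposition, and excess malonate limits dialkylation.

Step 14
Reactants: 23
Product: 24 2-[(2E)-3,7-dimethylocta-2,6-dien-1-yl]propanedioic acid
Conditions: KOH, EtOH–H2O, 23 °C; then cold 1 M aq. HCl to pH 2, 0 °C
Reagents that add atoms: potassium hydroxide, [K+].[OH-]
Why: saponification of both esters at room temperature with cold acidification should give the malonic acid without decarboxylation or hydration of the geranyl alkenes.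

Step 15
Reactants: 24
Product: 25 2-[(2E)-3,7-dimethylocta-2,6-dien-1-yl]propanedioyl dichloride
Conditions: 1-chloro-N,N,2-trimethylprop-1-en-1-amine (2.2 equiv), CH2Cl2, 0 → 23 °C; used at once
Reagents that add atoms: 1-chloro-N,N,2-trimethylprop-1-en-1-amine (Ghosez reagent), CC(C)=C(Cl)N(C)C
Why: acid chloride formation with the Ghosez α-chloroenamine is neutral and releases no HCl, which protects the acid-sensitive trisubstituted alkenes.

Step 16
Reactants: 20; 25
Product: 27 bicyclo[4.3.1] geranyl enol (rings A + E + D), via diketo acid chloride 26 (not isolated)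
Conditions: Et2O, −20 → 23 °C; then aq. KOH, BnEt3NCl, 23 °C; then aq. citric acid
Reagents that add atoms: none
Why: Effenberger cyclization, a (3+3) double C-acylation: the tetrasubstituted silyl enol ether attacks one acid chloride of 25 through C3 with loss of Me3SiCl to give 26, and under aqueous KOH with the phase-transfer salt the C2 ketone enolizes toward C1, its only α-hydrogens, and C1 attacks the second acid chloride. The closest known reaction is the cyclization of cyclohexanone enol ethers with malonyl dichlorides to bicyclo[3.3.1]nonane-2,4,9-triones; here a cycloheptanone enol ether should give the bicyclo[4.3.1] homologue. Ring A closes by a 6-(enolendo)-exo-trig C-acylation that forms C1–C9 after the intermolecular C3–C4 bond. C3 is controlled by C11, because the electrophile approaches the enol ether face that carries the C11 hydrogen, away from C10 and the C12 methyl groups (cis ring fusion); C1 is controlled by the tether, because the three-atom C4–C5–C9 bridge can reach only that same face of ring E. The step needs C- over O-acylation at both ends and this facial selectivity: the first is secured by the silyl enol ether and by the basic second stage, where the product is drained off as the stabilized C4/C5/C9 enolate thanks to the C5 hydrogen, the second by the single C11 stereocentre.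

Step 17
Reactants: 27
Product: 28 C5 bromide of 27
Conditions: N-bromosuccinimide, CH2Cl2, −78 → 0 °C, dark
Reagents that add atoms: N-bromosuccinimide, O=C1CCC(=O)N1Br
Why: electrophilic α-bromination of the enolized 2-substituted 1,3-diketone, whose C5 is far more nucleophilic than the isolated alkenes; the C5 configuration does not matter because the centre becomes a planar radical.

Step 18
Reactants: 28
Product: 29 cage triketone (target without the benzoyl group)
Conditions: Bu3SnH (1.2 equiv, syringe pump), AIBN (10 mol %), benzene (0.005 M), 80 °C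
Reagents that add atoms: none
Why: tin hydride-mediated radical cyclization, in which the electrophilic C5 radical between two carbonyls adds 6-endo-trig to the terminal carbon C6 of the electron-rich methylidene (C5–C6, ring B and the cage) and the tertiary C7 radical takes hydrogen from Bu3SnH on its only open, outer face, so that C5 and C7 are set by the cage geometry.

Step 19
Reactants: 29
Product: 30 target CNP0168637.1
Conditions: lithium 2,2,6,6-tetramethylpiperidide (from the amine and n-BuLi), THF, −78 °C; then PhCOCl, −78 → 0 °C
Reagents that add atoms: benzoyl chloride, O=C(Cl)c1ccccc1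
Why: bridgehead deprotonation and C-acylation: C1–H is the only acidic hydrogen left and lies between the C2 and C9 carbonyls, and the pyramidal bridgehead carbanion cannot become a planar enolate, so it should be acylated at carbon with retention.

**Compound list**
1 | isobutyronitrile | CC(C)C#N | starting material
2 | (4-bromobut-1-yn-1-yl)trimethylsilane | C[Si](C)(C)C#CCCBr | starting material
3 | 2,2-dimethyl-6-(trimethylsilyl)hex-5-ynenitrile | CC(C)(C#N)CCC#C[Si](C)(C)C | intermediate
4 | 2,2-dimethyl-6-(trimethylsilyl)hex-5-yn-1-imine (aldimine, formed as its aluminium derivative) | CC(C)(C=N)CCC#C[Si](C)(C)C | intermediate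
5 | 2,2-dimethyl-6-(trimethylsilyl)hex-5-ynal | CC(C)(C=O)CCC#C[Si](C)(C)C | intermediate
6 | 3-methylbutan-2-one | CC(C)C(C)=O | starting material
7 | 2,2-dimethylhex-5-ynal | CC(C)(C=O)CCC#C | intermediate
8 | 5-hydroxy-2,6,6-trimethyldec-9-yn-3-one | CC(C)C(=O)CC(O)C(C)(C)CCC#C | intermediate
9 | (4E)-2,6,6-trimethyldec-4-en-9-yn-3-one | CC(C)C(=O)/C=C/C(C)(C)CCC#C | intermediate
10 | (4E)-2,6,6-trimethyldeca-2,4-dien-9-yn-3-yl trifluoromethanesulfonate | CC(C)=C(OS(=O)(=O)C(F)(F)F)/C=C/C(C)(C)CCC#C | intermediate
11 | (3E)-5,5-dimethyl-2-(propan-2-ylidene)non-3-en-8-yn-1-ol | CC(C)=C(CO)/C=C/C(C)(C)CCC#C | intermediate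
12 | {(1S)-1-[(1E)-3,3-dimethylhept-1-en-6-yn-1-yl]-2,2-dimethylcyclopropyl}methanol | OC[C@@]1(/C=C/C(C)(C)CCC#C)C(C)(C)C1 | intermediate
13 | [(8aR)-1,1,6,6-tetramethyl-1,2,3,5,6,8a-hexahydroazulen-7-yl]methanol | OCC1=C[C@@H]2C(C)(C)CCC2=CCC1(C)C | intermediate
14 | N-{[(8aR)-1,1,6,6-tetramethyl-1,2,3,5,6,8a-hexahydroazulen-7-yl]methyl}-2-nitrobenzenesulfonohydrazide | NN(CC1=C[C@@H]2C(C)(C)CCC2=CCC1(C)C)S(=O)(=O)c1ccccc1[N+](=O)[O-] | intermediate
15 | {[(8aR)-1,1,6,6-tetramethyl-1,2,3,5,6,8a-hexahydroazulen-7-yl]methyl}diazene | N=NCC1=C[C@@H]2C(C)(C)CCC2=CCC1(C)C | intermediate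
16 | (8aR)-1,1,6,6-tetramethyl-7-methylidene-1,2,3,5,6,7,8,8a-octahydroazulene | C=C1C[C@@H]2C(C)(C)CCC2=CCC1(C)C | intermediate
17 | (8aR)-3a,4-epoxy-1,1,6,6-tetramethyl-7-methylidenedecahydroazulene (C2–C3 epoxide, either face) | C=C1C[C@@H]2C(C)(C)CCC23OC3CC1(C)C | intermediate
18 | (8aS)-1,1,6,6-tetramethyl-7-methylidenedecahydroazulen-4-ol (C2 alcohol, C2 and C3 unassigned) | C=C1C[C@@H]2C(C)(C)CCC2C(O)CC1(C)C | intermediate
19 | (8aS)-1,1,6,6-tetramethyl-7-methylideneoctahydroazulen-4(1H)-one (C2 ketone, either C3 epimer) | C=C1C[C@@H]2C(C)(C)CCC2C(=O)CC1(C)C | intermediate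
20 | trimethyl{[(8aR)-1,1,6,6-tetramethyl-7-methylidene-1,2,3,5,6,7,8,8a-octahydroazulen-4-yl]oxy}silane (C2=C3 silyl enol ether) | C=C1C[C@@H]2C(C)(C)CCC2=C(O[Si](C)(C)C)CC1(C)C | intermediate
21 | diethyl malonate | CCOC(=O)CC(=O)OCC | starting material
22 | geranyl bromide, (2E)-1-bromo-3,7-dimethylocta-2,6-diene | CC(C)=CCC/C(C)=C/CBr | starting material
23 | diethyl 2-[(2E)-3,7-dimethylocta-2,6-dien-1-yl]propanedioate | CC(C)=CCC/C(C)=C/CC(C(=O)OCC)C(=O)OCC | intermediate
24 | 2-[(2E)-3,7-dimethylocta-2,6-dien-1-yl]propanedioic acid | CC(C)=CCC/C(C)=C/CC(C(=O)O)C(=O)O | intermediate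
25 | 2-[(2E)-3,7-dimethylocta-2,6-dien-1-yl]propanedioyl dichloride | CC(C)=CCC/C(C)=C/CC(C(Cl)=O)C(Cl)=O | intermediate
26 | diketo acid chloride: ketone 19 C-acylated at C3 by one COCl of 25, new C3–C4 bond cis to the C11 hydrogen, C5 unassigned | CC(C)=CCC/C(C)=C/CC(C(Cl)=O)C(=O)[C@]12CCC(C)(C)[C@H]1CC(=C)C(C)(C)CC2=O | intermediate
27 | bicyclo[4.3.1] enol: ring A closed over ring E and fused to ring D; C2 and C9 ketones, C4 enol (C4=C5), C5 geranyl, C1–H, C7 methylidene; C3–C4 and C1–C9 on the face of the C11 hydrogen | CC(C)=CCC/C(C)=C/CC1=C(O)[C@]23CCC(C)(C)[C@H]2CC(=C)C(C)(C)[C@H](C1=O)C3=O | intermediate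
28 | C5 bromide of 27 (2-bromo-2-geranyl-1,3-diketone, C5 epimers) | CC(C)=CCC/C(C)=C/CC1(Br)C(=O)[C@]23CCC(C)(C)[C@H]2CC(=C)C(C)(C)[C@H](C1=O)C3=O | intermediate
29 | cage triketone: rings A, B, E and D closed, C5 geranyl, C1–H, C7–H outside the cage | CC(C)=CCC/C(C)=C/C[C@@]12C[C@H]3C[C@@H]4C(C)(C)CC[C@]4(C1=O)C(=O)[C@@H](C2=O)C3(C)C | intermediate
30 | CNP0168637.1 (29 with benzoyl on C1) | CC(C)=CCC/C(C)=C/C[C@@]12C[C@H]3C[C@@H]4C(C)(C)CC[C@]4(C1=O)C(=O)[C@@](C(=O)c1ccccc1)(C2=O)C3(C)C | target

**Count**
Total: 19 steps. Longest linear sequence: 16 steps (steps 1–12, then 16–19); the malonyl branch (steps 13–15) joins at step 16.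

**Steps most likely to fail**

Step 16. O-acylation may compete at either stage, giving pyranone or enol ester products. The monosubstituted malonyl dichloride may also lose HCl to an acylketene that oligomerizes before the hindered C3 is acylated. The fallback sets out from 20 and runs the annulation with unsubstituted malonyl dichloride, the reagent for which this cyclization is best established (Et2O, −20 °C; then aq. KOH, BnEt3NCl). This should give the C5-unsubstituted bicyclic enol F1. C-alkylation of its diketone enolate at C5 with geranyl bromide 22 (aq. KOH, BnEt3NCl, 23 °C) then comes back to the route at 27.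

Step 18. The C5 radical may be reduced before it cyclizes, the bromide may be removed by a polar bromine transfer to the tin hydride, or the radical may add to the geranyl alkenes. The fallback is ionic and sets out from 27. Hydroboration of the methylidene on its outer face with 9-BBN (in excess because of the acidic enol) and oxidation with NaBO3 should give the C6 primary alcohol F2 with the C7 hydrogen outside. I2, PPh3 and imidazole turn it into the C6 iodide F3. Cs2CO3 in DMF then closes C5–C6 by intramolecular C-alkylation of the diketone enolate and comes back at 29.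

Step 19. Deprotonation of the rigid cage bridgehead may fail, or the base and the acyl chloride may instead open the non-enolizable triketone by retro-Claisen cleavage. The fallback moves the benzoylation in front of the cage closure and sets out from 27. O-methylation (Me3SiCHN2, MeOH–toluene) gives the C4 methyl enol ether F4, and the C9 regioisomer is separated. Bridgehead lithiation with lithium 2,2,6,6-tetramethylpiperidide and a PhCOCl quench, on the bicyclic vinylogous ester for which bridgehead acylation is best established, gives the C1-benzoylated methyl enol ether F5. LiCl in DMSO at 120 °C removes the methyl group to give the C1-benzoylated enol F6. N-Bromosuccinimide gives the C1-benzoylated C5 bromide F7, and Bu3SnH with AIBN closes the cage as in step 18 and comes back at 30.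

**Further compounds**
F1 | step 16 | C5-unsubstituted bicyclic enol (27 without the geranyl group) | C1=C(O)[C@]23CCC(C)(C)[C@H]2CC(=C)C(C)(C)[C@H](C1=O)C3=O
F2 | step 18 | C6 primary alcohol (27 hydroborated at the methylidene, C7–H outside) | CC(C)=CCC/C(C)=C/CC1=C(O)[C@]23CCC(C)(C)[C@H]2C[C@H](CO)C(C)(C)[C@H](C1=O)C3=O
F3 | step 18 | C6 iodide | CC(C)=CCC/C(C)=C/CC1=C(O)[C@]23CCC(C)(C)[C@H]2C[C@H](CI)C(C)(C)[C@H](C1=O)C3=O
F4 | step 19 | C4 methyl enol ether of 27 | CC(C)=CCC/C(C)=C/CC1=C(OC)[C@]23CCC(C)(C)[C@H]2CC(=C)C(C)(C)[C@H](C1=O)C3=O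
F5 | step 19 | C1-benzoylated methyl enol ether | CC(C)=CCC/C(C)=C/CC1=C(OC)[C@]23CCC(C)(C)[C@H]2CC(=C)C(C)(C)[C@](C(=O)c2ccccc2)(C1=O)C3=O
F6 | step 19 | C1-benzoylated enol | CC(C)=CCC/C(C)=C/CC1=C(O)[C@]23CCC(C)(C)[C@H]2CC(=C)C(C)(C)[C@](C(=O)c2ccccc2)(C1=O)C3=O
F7 | step 19 | C1-benzoylated C5 bromide | CC(C)=CCC/C(C)=C/CC1(Br)C(=O)[C@]23CCC(C)(C)[C@H]2CC(=C)C(C)(C)[C@](C(=O)c2ccccc2)(C1=O)C3=O
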